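**Retrosynthetic overview**
- Target ⇐ bis-silyl dimethyl ester (fluoride, then LiOH); the C2=C3 (E) enoate ⇐ Horner–Wadsworth–Emmons olefination of a C3 methyl ketone.
- C8–C9 ⇐ Wittig olefination and hydrogenation joining a C3–C8 epoxy keto aldehyde (west) to a C9–C15 phosphonium salt (east).
- West: keto aldehyde ⇐ glycol cleavage of a cyclohexane-1,2-diol ⇐ 2,3-epoxycyclohexanone ⇐ (R)-3,5-dimethylcyclohex-2-enone ⇐ enantioselective intramolecular aldol condensation of achiral 4-methylheptane-2,6-dione. This ring closure sets C7, locks the cis geometry of the later oxirane and relays C7 to C4/C5.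
- East: Evans syn-aldol of the N-crotonyl oxazolidinone dienolate with 4-chlorobutanal (C12, C13); vinyl → CH2OH by ozonolysis.
- Ring order: carbocycle (aldol condensation) → oxirane (conjugate addition of hydroperoxide, then ring closure) → carbocycle opened by periodate, leaving the oxirane as the only ring.

Assumption: the SMILES is taken literally, i.e. (2E,4S,5R,7S,12S,13R)-4,5-epoxy-12-hydroxy-13-(hydroxymethyl)-3,5,7-trimethyltetradec-2-enedioic acid (numbered from the enoic acid carbon), with C3 and C6 cis on the oxirane and 12-OH/13-CH2OH syn along the C11–C14 zigzag.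
Abbreviation: TBS = tert-butyldimethylsilyl; atom labels C1–C15 refer to the target numbering above (C15 = hydroxymethyl carbon).

**West fragment**

Step 1
Reactants: 1 dimethyl 3-methylpentanedioate
Product: 2 N1,N5-dimethoxy-N1,N5,3-trimethylpentanediamide
Conditions: MeNH(OMe)·HCl (3 equiv), i-PrMgCl (6 equiv), THF, −20 → 0 °C
Reagents that add atoms: N,O-dimethylhydroxylamine hydrochloride, CNOC.Cl
Why: Aminolysis of both esters by the chloromagnesium amide made in the flask (Weinreb amide formation) gives a diamide that accepts exactly one methyl nucleophile per carbonyl.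

Step 2
Reactants: 2 N1,N5-dimethoxy-N1,N5,3-trimethylpentanediamide
Product: 3 4-methylheptane-2,6-dione
Conditions: MeMgBr (2.6 equiv), THF, 0 °C; aq NH4Cl
Reagents that add atoms: methylmagnesium bromide, C[Mg]Br
Why: Weinreb ketone synthesis, in which the chelated tetrahedral adducts persist until the quench, so there is no over-addition and no premature aldol reaction of the achiral 1,5-diketone.

Step 3
Reactants: 3 4-methylheptane-2,6-dione
Product: 5 (5R)-3,5-dimethylcyclohex-2-en-1-one, via ketol 4 (not isolated)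
Conditions: 9-amino-9-deoxy-epi-quinidine (20 mol %), AcOH (60 mol %), toluene, −15 °C, 72 h
Reagents that add atoms: none
Why: Primary-amine (enamine) catalysed desymmetrising intramolecular aldol condensation, in which the chiral cinchona amine selects one of the two enantiotopic acetonyl arms as the enamine donor, so ring closure and dehydration set the methyl-bearing centre (C7 of the target); the quinine-derived pseudoenantiomer gives ent-5, so the sense is confirmed by optical rotation before going on.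

Step 4
Reactants: 5 (5R)-3,5-dimethylcyclohex-2-en-1-one
Product: 6 (2R,3R,5R)-2,3-epoxy-3,5-dimethylcyclohexan-1-one
Conditions: 30% aq H2O2, NaOH (0.3 equiv), MeOH, 0 → 15 °C
Reagents that add atoms: hydrogen peroxide, OO
Why: Weitz–Scheffer nucleophilic epoxidation, in which hydroperoxide adds in a conjugate (oxa-Michael) fashion axially and anti to the C5 methyl group and the enolate then closes the oxirane, so O is trans to the ring methyl (C4 and C5 of the target) and the ring fusion forces the two future chain arms to be cis.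

Step 5
Reactants: 6 (2R,3R,5R)-2,3-epoxy-3,5-dimethylcyclohexan-1-one
Product: 8 (2R,3R,5R)-2,3-epoxy-6-hydroxy-3,5-dimethylcyclohexan-1-one (C6 epimers), via potassium enolate 7 (not isolated)
Conditions: KN(SiMe3)2, THF, −78 °C; then 2-(phenylsulfonyl)-3-phenyloxaziridine, −78 °C; aq NH4Cl
Reagents that add atoms: 2-(phenylsulfonyl)-3-phenyloxaziridine, O=S(=O)(c1ccccc1)N1OC1c1ccccc1
Why: Kinetic enolisation on the only enolisable side (C6) followed by electrophilic hydroxylation with the N-sulfonyloxaziridine (Davis oxidation); the new carbinol centre is destroyed in step 7, so its configuration does not matter.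

Step 6
Reactants: 8 (2R,3R,5R)-2,3-epoxy-6-hydroxy-3,5-dimethylcyclohexan-1-one
Product: 9 (2S,3R,5R)-2,3-epoxy-1,3,5-trimethylcyclohexane-1,6-diol (C1 and C6 epimers)
Conditions: MeLi (3 equiv), THF, −78 °C; aq NH4Cl
Reagents that add atoms: methyllithium, [Li]C
Why: 1,2-Addition of methyllithium to the ketone (the first equivalent deprotonates OH) installs the future C3 methyl group, the hindered trisubstituted epoxide being inert at −78 °C and both new centres being lost in step 7.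

Step 7
Reactants: 9 (2S,3R,5R)-2,3-epoxy-1,3,5-trimethylcyclohexane-1,6-diol
Product: 10 (2R)-3-[(2R,3R)-3-acetyl-2-methyloxiran-2-yl]-2-methylpropanal
Conditions: NaIO4, THF/pH 7 phosphate buffer, 0 °C → rt; used at once
Reagents that add atoms: none
Why: Malaprade glycol cleavage opens the carbocycle between the two carbinol carbons to give the C3 methyl ketone and the C8 aldehyde, the buffered cold conditions sparing the oxirane and the α-methyl centre (C7).

**East fragment**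

Step 8
Reactants: 11 (4R)-4-benzyl-1,3-oxazolidin-2-one; 12 (2E)-but-2-enoyl chloride
Product: 14 (4R)-4-benzyl-3-[(2E)-but-2-enoyl]-1,3-oxazolidin-2-one, via lithium salt 13 (not isolated)
Conditions: n-BuLi, THF, −78 °C; then 12, −78 → 0 °C
Reagents that add atoms: none
Why: N-Acylation of the lithiated oxazolidinone by the acid chloride gives the chiral crotonyl imide.

Step 9
Reactants: 15 4-chlorobutan-1-ol
Product: 16 4-chlorobutanal
Conditions: TEMPO (1 mol %), KBr (10 mol %), NaOCl (1.1 equiv), NaHCO3, CH2Cl2/H2O, 0 °C; used as dried solution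
Reagents that add atoms: none
Why: Anelli (oxoammonium) oxidation stops cleanly at the aldehyde and leaves the primary chloride untouched.

Step 10
Reactants: 14 (4R)-4-benzyl-3-[(2E)-but-2-enoyl]-1,3-oxazolidin-2-one; 16 4-chlorobutanal
Product: 18 (4R)-4-benzyl-3-[(2R,3S)-6-chloro-2-ethenyl-3-hydroxyhexanoyl]-1,3-oxazolidin-2-one, via boron dienolate 17 (not isolated)
Conditions: Bu2BOTf, Et3N, CH2Cl2, −78 → 0 °C; then 16, −78 → 0 °C; pH 7 buffer, MeOH, 30% H2O2, 0 °C
Reagents that add atoms: none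
Why: Evans boron aldol of the (Z)-dienolate, which reacts at its α-carbon through a Zimmerman–Traxler chair with the aldehyde on the face away from the benzyl group, giving the syn adduct with C13 (R) and C12 (S) under auxiliary control.

Step 11
Reactants: 18 (4R)-4-benzyl-3-[(2R,3S)-6-chloro-2-ethenyl-3-hydroxyhexanoyl]-1,3-oxazolidin-2-one
Product: 19 (4R)-4-benzyl-3-[(2R,3S)-6-chloro-2-ethenyl-3-(TBSO)hexanoyl]-1,3-oxazolidin-2-one
Conditions: TBSOTf, 2,6-lutidine, CH2Cl2, −78 → 0 °C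
Reagents that add atoms: tert-butyldimethylsilyl trifluoromethanesulfonate, CC(C)(C)[Si](C)(C)OS(=O)(=O)C(F)(F)F
Why: O-Silylation of the hindered secondary aldol hydroxyl blocks retro-aldol and tetrahydrofuran formation with the δ-chloride.

Step 12
Reactants: 19 (4R)-4-benzyl-3-[(2R,3S)-6-chloro-2-ethenyl-3-(TBSO)hexanoyl]-1,3-oxazolidin-2-one
Product: 21 (4R)-4-benzyl-3-[(2R,3S)-6-chloro-2-(hydroxymethyl)-3-(TBSO)hexanoyl]-1,3-oxazolidin-2-one, via ozonide 20 (not isolated)
Conditions: O3, CH2Cl2, −78 °C; then MeOH, NaBH4, −78 → 0 °C (short)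
Reagents that add atoms: ozone, [O-][O+]=O
Why: Ozonolysis of the only alkene with direct borohydride reduction of the ozonide turns vinyl into CH2OH (C15) without accumulating the epimerisable α-formyl imide, so C13 is kept.

Step 13
Reactants: 21 (4R)-4-benzyl-3-[(2R,3S)-6-chloro-2-(hydroxymethyl)-3-(TBSO)hexanoyl]-1,3-oxazolidin-2-one
Product: 22 (4R)-4-benzyl-3-[(2R,3S)-6-chloro-3-(TBSO)-2-(TBSOCH2)hexanoyl]-1,3-oxazolidin-2-one
Conditions: TBSCl, imidazole, DMF, rt
Reagents that add atoms: tert-butyldimethylsilyl chloride, CC(C)(C)[Si](C)(C)Cl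
Why: Silylation of the primary alcohol gives a diol protection that is later removed by fluoride without acid, which the final vinyl epoxide would not tolerate.

Step 14
Reactants: 22 (4R)-4-benzyl-3-[(2R,3S)-6-chloro-3-(TBSO)-2-(TBSOCH2)hexanoyl]-1,3-oxazolidin-2-one
Product: 24 (2R,3S)-6-chloro-3-(TBSO)-2-(TBSOCH2)hexanoic acid, via peroxy acid 23 (not isolated)
Conditions: LiOH, 30% H2O2, THF/H2O (3:1), 0 °C; Na2SO3; cold 1 M HCl to pH 3
Reagents that add atoms: hydrogen peroxide, OO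
Why: Hydroperoxide attacks the exocyclic imide carbonyl selectively (Evans auxiliary cleavage) and is too weakly basic to epimerise C13 or displace the chloride.

Step 15
Reactants: 24 (2R,3S)-6-chloro-3-(TBSO)-2-(TBSOCH2)hexanoic acid
Product: 25 methyl (2R,3S)-6-chloro-3-(TBSO)-2-(TBSOCH2)hexanoate
Conditions: Me3SiCHN2, toluene/MeOH (4:1), 0 °C → rt
Reagents that add atoms: (trimethylsilyl)diazomethane, C[Si](C)(C)C=[N+]=[N-]
Why: Neutral O-methylation of the carboxylic acid by diazomethane generated in the flask esterifies without touching the silyl ethers or the α-centre.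

Step 16
Reactants: 25 methyl (2R,3S)-6-chloro-3-(TBSO)-2-(TBSOCH2)hexanoate
Product: 27 [(4S,5R)-6-methoxy-6-oxo-4-(TBSO)-5-(TBSOCH2)hexyl]triphenylphosphonium iodide, via alkyl iodide 26 (not isolated)
Conditions: NaI (3 equiv), PPh3 (2 equiv), MeCN, reflux, 48 h
Reagents that add atoms: triphenylphosphine, c1ccccc1P(c1ccccc1)c1ccccc1; sodium iodide, [Na+].[I-]
Why: Finkelstein exchange followed by SN2 quaternisation of the unhindered primary iodide by triphenylphosphine; silyl ethers and the hindered methyl ester are inert.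

**Coupling and endgame**

Step 17
Reactants: 27 [(4S,5R)-6-methoxy-6-oxo-4-(TBSO)-5-(TBSOCH2)hexyl]triphenylphosphonium iodide; 10 (2R)-3-[(2R,3R)-3-acetyl-2-methyloxiran-2-yl]-2-methylpropanal
Product: 29 methyl (2R,3S,6Z,8R)-9-[(2R,3R)-3-acetyl-2-methyloxiran-2-yl]-8-methyl-3-(TBSO)-2-(TBSOCH2)non-6-enoate, via ylide 28 (not isolated)
Conditions: 27 (1.1 equiv), NaN(SiMe3)2 (1.05 equiv), THF, −78 °C; then 10, −78 → 0 °C
Reagents that add atoms: none
Why: Wittig olefination with a non-stabilised ylide, which at −78 °C reacts much faster with the aldehyde than with the methyl ketone or the remote ester and does not epimerise the α-methyl centre; the alkene geometry is irrelevant.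

Step 18
Reactants: 29 methyl (2R,3S,6Z,8R)-9-[(2R,3R)-3-acetyl-2-methyloxiran-2-yl]-8-methyl-3-(TBSO)-2-(TBSOCH2)non-6-enoate
Product: 30 methyl (2R,3S,8S)-9-[(2R,3R)-3-acetyl-2-methyloxiran-2-yl]-8-methyl-3-(TBSO)-2-(TBSOCH2)nonanoate
Conditions: H2 (1 atm), RhCl(PPh3)3 (10 mol %), benzene/EtOH (1:1), rt
Reagents that add atoms: none
Why: Homogeneous hydrogenation with Wilkinson's catalyst saturates the disubstituted C8=C9 alkene without hydrogenolysis of the α,β-epoxy ketone, which a heterogeneous palladium catalyst would risk.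

Step 19
Reactants: 30 methyl (2R,3S,8S)-9-[(2R,3R)-3-acetyl-2-methyloxiran-2-yl]-8-methyl-3-(TBSO)-2-(TBSOCH2)nonanoate
Product: 31 dimethyl (2E,4S,5R,7S,12S,13R)-4,5-epoxy-3,5,7-trimethyl-12-(TBSO)-13-(TBSOCH2)tetradec-2-enedioate
Conditions: (MeO)2P(O)CH2CO2Me (3 equiv), NaH (2.8 equiv), THF, 0 → 45 °C
Reagents that add atoms: trimethyl phosphonoacetate, COC(=O)CP(=O)(OC)OC
Why: Horner–Wadsworth–Emmons olefination of the activated α,β-epoxy methyl ketone places the ester trans to the bulky oxiranyl group (E major, minor Z isomer removed by chromatography), the phosphonate anion being too weak a base to affect the ester α-centre or the epoxide.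

Step 20
Reactants: 31 dimethyl (2E,4S,5R,7S,12S,13R)-4,5-epoxy-3,5,7-trimethyl-12-(TBSO)-13-(TBSOCH2)tetradec-2-enedioate
Product: 32 dimethyl (2E,4S,5R,7S,12S,13R)-4,5-epoxy-12-hydroxy-13-(hydroxymethyl)-3,5,7-trimethyltetradec-2-enedioate
Conditions: Bu4NF (4 equiv), AcOH (4 equiv), THF, 0 °C → rt
Reagents that add atoms: none
Why: Fluoride-mediated desilylation buffered with acetic acid frees both hydroxyls without acid (vinyl epoxide) or strong base (β-hydroxy ester).

Step 21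
Reactants: 32 dimethyl (2E,4S,5R,7S,12S,13R)-4,5-epoxy-12-hydroxy-13-(hydroxymethyl)-3,5,7-trimethyltetradec-2-enedioate
Product: 33 (2E,4S,5R,7S,12S,13R)-4,5-epoxy-12-hydroxy-13-(hydroxymethyl)-3,5,7-trimethyltetradec-2-enedioic acid (CNP0468463.2)
Conditions: LiOH (8 equiv), THF/MeOH/H2O (3:1:1), 0 °C → rt; then cold 0.5 M HCl to pH 4, immediate extraction
Reagents that add atoms: lithium hydroxide, [Li+].[OH-]
Why: Saponification of both methyl esters, with the trisubstituted epoxide resistant to hydroxide at room temperature and the carboxylate formed at C14 protecting C13 from epimerisation.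

**Compound list**
1 | dimethyl 3-methylpentanedioate | COC(=O)CC(C)CC(=O)OC | starting material
2 | N1,N5-dimethoxy-N1,N5,3-trimethylpentanediamide | CON(C)C(=O)CC(C)CC(=O)N(C)OC | intermediate
3 | 4-methylheptane-2,6-dione | CC(=O)CC(C)CC(C)=O | intermediate
4 | (5R)-3-hydroxy-3,5-dimethylcyclohexan-1-one (ketol, C3 epimers, not isolated) | O=C1CC(C)(O)C[C@@H](C)C1 | intermediate
5 | (5R)-3,5-dimethylcyclohex-2-en-1-one | O=C1C=C(C)C[C@@H](C)C1 | intermediate
6 | (2R,3R,5R)-2,3-epoxy-3,5-dimethylcyclohexan-1-one | O=C2[C@@H]1O[C@]1(C)C[C@@H](C)C2 | intermediate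
7 | potassium C1=C6 enolate of 6 (not isolated) | [K+].[O-]C=2[C@@H]1O[C@]1(C)C[C@@H](C)C2 | intermediate
8 | (2R,3R,5R)-2,3-epoxy-6-hydroxy-3,5-dimethylcyclohexan-1-one (C6 epimers) | O=C2[C@@H]1O[C@]1(C)C[C@@H](C)C2O | intermediate
9 | (2S,3R,5R)-2,3-epoxy-1,3,5-trimethylcyclohexane-1,6-diol (C1 and C6 epimers) | CC2(O)[C@@H]1O[C@]1(C)C[C@@H](C)C2O | intermediate
10 | (2R)-3-[(2R,3R)-3-acetyl-2-methyloxiran-2-yl]-2-methylpropanal | CC(=O)[C@@H]1O[C@]1(C)C[C@@H](C)C=O | intermediate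
11 | (4R)-4-benzyl-1,3-oxazolidin-2-one | O=C1N[C@H](Cc2ccccc2)CO1 | starting material
12 | (2E)-but-2-enoyl chloride | C/C=C/C(Cl)=O | starting material
13 | lithium salt of 11 (not isolated) | [Li+].O=C1[N-][C@H](Cc2ccccc2)CO1 | intermediate
14 | (4R)-4-benzyl-3-[(2E)-but-2-enoyl]-1,3-oxazolidin-2-one | C/C=C/C(=O)N1[C@H](Cc2ccccc2)COC1=O | intermediate
15 | 4-chlorobutan-1-ol | OCCCCCl | starting material
16 | 4-chlorobutanal | O=CCCCCl | intermediate
17 | dibutylboron (Z)-dienolate of 14 (not isolated) | C=C/C=C(\OB(CCCC)CCCC)N1[C@H](Cc2ccccc2)COC1=O | intermediate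
18 | (4R)-4-benzyl-3-[(2R,3S)-6-chloro-2-ethenyl-3-hydroxyhexanoyl]-1,3-oxazolidin-2-one | ClCCC[C@H](O)[C@@H](C=C)C(=O)N1[C@H](Cc2ccccc2)COC1=O | intermediate
19 | (4R)-4-benzyl-3-[(2R,3S)-6-chloro-2-ethenyl-3-(TBSO)hexanoyl]-1,3-oxazolidin-2-one | ClCCC[C@H](O[Si](C)(C)C(C)(C)C)[C@@H](C=C)C(=O)N1[C@H](Cc2ccccc2)COC1=O | intermediate
20 | secondary ozonide (1,2,4-trioxolane) of 19 (not isolated) | ClCCC[C@H](O[Si](C)(C)C(C)(C)C)[C@@H](C3OOCO3)C(=O)N1[C@H](Cc2ccccc2)COC1=O | intermediate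
21 | (4R)-4-benzyl-3-[(2R,3S)-6-chloro-2-(hydroxymethyl)-3-(TBSO)hexanoyl]-1,3-oxazolidin-2-one | ClCCC[C@H](O[Si](C)(C)C(C)(C)C)[C@@H](CO)C(=O)N1[C@H](Cc2ccccc2)COC1=O | intermediate
22 | (4R)-4-benzyl-3-[(2R,3S)-6-chloro-3-(TBSO)-2-(TBSOCH2)hexanoyl]-1,3-oxazolidin-2-one | ClCCC[C@H](O[Si](C)(C)C(C)(C)C)[C@@H](CO[Si](C)(C)C(C)(C)C)C(=O)N1[C@H](Cc2ccccc2)COC1=O | intermediate
23 | (2R,3S)-6-chloro-3-(TBSO)-2-(TBSOCH2)hexaneperoxoic acid (not isolated) | ClCCC[C@H](O[Si](C)(C)C(C)(C)C)[C@@H](CO[Si](C)(C)C(C)(C)C)C(=O)OO | intermediate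
24 | (2R,3S)-6-chloro-3-(TBSO)-2-(TBSOCH2)hexanoic acid | ClCCC[C@H](O[Si](C)(C)C(C)(C)C)[C@@H](CO[Si](C)(C)C(C)(C)C)C(=O)O | intermediate
25 | methyl (2R,3S)-6-chloro-3-(TBSO)-2-(TBSOCH2)hexanoate | ClCCC[C@H](O[Si](C)(C)C(C)(C)C)[C@@H](CO[Si](C)(C)C(C)(C)C)C(=O)OC | intermediate
26 | methyl (2R,3S)-6-iodo-3-(TBSO)-2-(TBSOCH2)hexanoate (not isolated) | ICCC[C@H](O[Si](C)(C)C(C)(C)C)[C@@H](CO[Si](C)(C)C(C)(C)C)C(=O)OC | intermediate
27 | [(4S,5R)-6-methoxy-6-oxo-4-(TBSO)-5-(TBSOCH2)hexyl]triphenylphosphonium iodide | [I-].c1ccccc1[P+](c1ccccc1)(c1ccccc1)CCC[C@H](O[Si](C)(C)C(C)(C)C)[C@@H](CO[Si](C)(C)C(C)(C)C)C(=O)OC | intermediate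
28 | phosphonium ylide of 27 (not isolated) | c1ccccc1P(c1ccccc1)(c1ccccc1)=CCC[C@H](O[Si](C)(C)C(C)(C)C)[C@@H](CO[Si](C)(C)C(C)(C)C)C(=O)OC | intermediate
29 | methyl (2R,3S,6Z,8R)-9-[(2R,3R)-3-acetyl-2-methyloxiran-2-yl]-8-methyl-3-(TBSO)-2-(TBSOCH2)non-6-enoate | CC(=O)[C@@H]1O[C@]1(C)C[C@@H](C)/C=C\CC[C@H](O[Si](C)(C)C(C)(C)C)[C@@H](CO[Si](C)(C)C(C)(C)C)C(=O)OC | intermediate
30 | methyl (2R,3S,8S)-9-[(2R,3R)-3-acetyl-2-methyloxiran-2-yl]-8-methyl-3-(TBSO)-2-(TBSOCH2)nonanoate | CC(=O)[C@@H]1O[C@]1(C)C[C@@H](C)CCCC[C@H](O[Si](C)(C)C(C)(C)C)[C@@H](CO[Si](C)(C)C(C)(C)C)C(=O)OC | intermediate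
31 | dimethyl (2E,4S,5R,7S,12S,13R)-4,5-epoxy-3,5,7-trimethyl-12-(TBSO)-13-(TBSOCH2)tetradec-2-enedioate | C/C(=C\C(=O)OC)[C@@H]1O[C@]1(C)C[C@@H](C)CCCC[C@H](O[Si](C)(C)C(C)(C)C)[C@@H](CO[Si](C)(C)C(C)(C)C)C(=O)OC | intermediate
32 | dimethyl (2E,4S,5R,7S,12S,13R)-4,5-epoxy-12-hydroxy-13-(hydroxymethyl)-3,5,7-trimethyltetradec-2-enedioate | C/C(=C\C(=O)OC)[C@@H]1O[C@]1(C)C[C@@H](C)CCCC[C@H](O)[C@@H](CO)C(=O)OC | intermediate
33 | (2E,4S,5R,7S,12S,13R)-4,5-epoxy-12-hydroxy-13-(hydroxymethyl)-3,5,7-trimethyltetradec-2-enedioic acid (CNP0468463.2) | C/C(=C\C(=O)O)[C@@H]1O[C@]1(C)C[C@@H](C)CCCC[C@H](O)[C@@H](CO)C(=O)O | target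

**Step count**
Total: 21 steps (west 1–7, east 8–16, joint line 17–21).
Longest linear sequence: 13 steps (8 or 9, then 10–16, then 17–21).

**Three steps most likely to fail, each with a fallback**

Step 3 (enantioselectivity, or sense, of the aldol condensation with the small methyl substituent). The fallback sets out from 3 and comes back at 5. Diketone 3 is cyclised without induction by the same intramolecular aldol condensation (KOH, MeOH) to racemic 3,5-dimethylcyclohex-2-en-1-one F1. Luche reduction (NaBH4, CeCl3·7H2O, MeOH, −78 °C) gives racemic cis-3,5-dimethylcyclohex-2-en-1-ol F2. Lipase-catalysed transesterification (Candida antarctica lipase B, vinyl acetate, hexane) acylates the 1R enantiomer, as expected from Kazlauskas' rule, to (1R,5R)-3,5-dimethylcyclohex-2-en-1-yl acetate F3, which is separated from the unreacted (1S,5S)-alcohol. Methanolysis (K2CO3, MeOH) gives (1R,5R)-3,5-dimethylcyclohex-2-en-1-ol F4, and MnO2 (CH2Cl2) oxidises it to 5.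

Step 5 (enolate hydroxylation next to the epoxide). The fallback sets out from 5 and comes back at 8. The oxygen is introduced before the epoxide: enone 5 is α'-acetoxylated with Mn(OAc)3 (benzene, reflux) to (6R)-4,6-dimethyl-2-oxocyclohex-3-en-1-yl acetate F5. Nucleophilic epoxidation under non-hydrolytic conditions (t-BuOOH, DBU, CH2Cl2), again anti to the ring methyl, gives (2R,3R,5R)-6-acetoxy-2,3-epoxy-3,5-dimethylcyclohexan-1-one F6. Mild methanolysis (K2CO3, MeOH, 0 °C) gives 8.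

Step 17 (aldehyde versus methyl ketone selectivity, α-epimerisation at C7, ylide next to an ester). The fallback sets out from 8 and comes back at 30. Hydroxy ketone 8 is cleaved directly with Pb(OAc)4 in MeOH/benzene to methyl (2R,3R)-3-methyl-3-[(2R)-2-methyl-3-oxopropyl]oxirane-2-carboxylate F7, which carries no ketone. Wittig reaction with ylide 28 gives methyl (2R,3S,6Z,8R)-9-[(2R,3R)-3-(methoxycarbonyl)-2-methyloxiran-2-yl]-8-methyl-3-(TBSO)-2-(TBSOCH2)non-6-enoate F8. Hydrogenation (H2, RhCl(PPh3)3) gives the saturated diester methyl (2R,3S,8S)-9-[(2R,3R)-3-(methoxycarbonyl)-2-methyloxiran-2-yl]-8-methyl-3-(TBSO)-2-(TBSOCH2)nonanoate F9. The unhindered, activated glycidic ester is converted selectively (MeNH(OMe)·HCl, i-PrMgCl, THF, −20 °C) into the Weinreb amide methyl (2R,3S,8S)-9-{(2R,3R)-3-[methoxy(methyl)carbamoyl]-2-methyloxiran-2-yl}-8-methyl-3-(TBSO)-2-(TBSOCH2)nonanoate F10. MeMgBr (THF, −78 °C) then gives ketone 30.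

**Further compounds**
F1 | step 3 | racemic 3,5-dimethylcyclohex-2-en-1-one | O=C1C=C(C)C[C@@H](C)C1.O=C1C=C(C)C[C@H](C)C1
F2 | step 3 | racemic cis-3,5-dimethylcyclohex-2-en-1-ol | O[C@H]1C=C(C)C[C@@H](C)C1.O[C@@H]1C=C(C)C[C@H](C)C1
F3 | step 3 | (1R,5R)-3,5-dimethylcyclohex-2-en-1-yl acetate | CC(=O)O[C@H]1C=C(C)C[C@@H](C)C1
F4 | step 3 | (1R,5R)-3,5-dimethylcyclohex-2-en-1-ol | O[C@H]1C=C(C)C[C@@H](C)C1
F5 | step 5 | (6R)-4,6-dimethyl-2-oxocyclohex-3-en-1-yl acetate (C1 epimers) | O=C2C=C(C)C[C@@H](C)C2OC(C)=O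
F6 | step 5 | (2R,3R,5R)-6-acetoxy-2,3-epoxy-3,5-dimethylcyclohexan-1-one (C6 epimers) | O=C2[C@@H]1O[C@]1(C)C[C@@H](C)C2OC(C)=O
F7 | step 17 | methyl (2R,3R)-3-methyl-3-[(2R)-2-methyl-3-oxopropyl]oxirane-2-carboxylate | COC(=O)[C@@H]1O[C@]1(C)C[C@@H](C)C=O
F8 | step 17 | methyl (2R,3S,6Z,8R)-9-[(2R,3R)-3-(methoxycarbonyl)-2-methyloxiran-2-yl]-8-methyl-3-(TBSO)-2-(TBSOCH2)non-6-enoate | COC(=O)[C@@H]1O[C@]1(C)C[C@@H](C)/C=C\CC[C@H](O[Si](C)(C)C(C)(C)C)[C@@H](CO[Si](C)(C)C(C)(C)C)C(=O)OC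
F9 | step 17 | methyl (2R,3S,8S)-9-[(2R,3R)-3-(methoxycarbonyl)-2-methyloxiran-2-yl]-8-methyl-3-(TBSO)-2-(TBSOCH2)nonanoate | COC(=O)[C@@H]1O[C@]1(C)C[C@@H](C)CCCC[C@H](O[Si](C)(C)C(C)(C)C)[C@@H](CO[Si](C)(C)C(C)(C)C)C(=O)OC
F10 | step 17 | methyl (2R,3S,8S)-9-{(2R,3R)-3-[methoxy(methyl)carbamoyl]-2-methyloxiran-2-yl}-8-methyl-3-(TBSO)-2-(TBSOCH2)nonanoate | CON(C)C(=O)[C@@H]1O[C@]1(C)C[C@@H](C)CCCC[C@H](O[Si](C)(C)C(C)(C)C)[C@@H](CO[Si](C)(C)C(C)(C)C)C(=O)OC
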